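**Plan** (isochromene numbering of the target, C1, O2, C3, C4, C4a, C5–C8, C8a, is used for all intermediates)
- Retrosynthesis: after unmasking of the phenols and of the side-chain acid (traced back to a silylated allylic alcohol), the C8–O ester bond and the O2–C3 bond of the pyran ring are cut together, giving a monocyclic (R)-ortho-quinol enynal and a protected orsellinic acid. The quinol is then cut at C7–O (back to a phenol), at C4a–C4 (aryl bromide plus enyne) and at C8a–C1 (formyl group).
- Enabling feature: the C8–O ester is allylic to the enol ether C8a=C1–O2 of the pyran ring. The target is therefore the C8 adduct of a carboxylic acid to the cation O2=C1–C8a=C8, which arises when the formyl oxygen of an enynal whose carbocycle is already sp3 at C7 closes the pyran ring onto C3.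
- Forward: the benzene ring (later carbocycle C4a–C8a) is formylated, demethylated and coupled to the enyne, then hydroxylation at C7 breaks its aromaticity. One gold-catalysed step closes the pyran ring and attaches the orsellinate at C8. The side chain is oxidised to the acid and the silyl groups are removed.
- Stereochemistry: C7 (R) comes from reagent control by a chiral iodyl reagent in the dearomatisation. C8 (R) comes from substrate control by C7 in the gold step (ester cis to the C7 hydroxyl). The E alkene is bought with the enynol.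

Key step: step 7

Assumption: the sense of induction of the chiral iodyl reagent on the phenol of step 5 cannot be assigned in advance; the route is written for the enantiomer of the valinol-derived reagent that gives the 6R quinol, to be established on a first run.

Step 1
Reactants: 1 5-bromo-2-methylanisole
Product: 2 2-bromo-4-methoxy-5-methylbenzaldehyde
Conditions: Cl2CHOMe, TiCl4, CH2Cl2, 0 °C; aqueous work-up
Reagents that add atoms: dichloromethyl methyl ether COC(Cl)Cl; water O
Why: Rieche formylation, in which the methoxy group directs the electrophile to its para position, the only activated site not flanked on both sides, so the formyl group should enter next to bromine.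

Step 2
Reactants: 2 2-bromo-4-methoxy-5-methylbenzaldehyde
Product: 3 2-bromo-4-hydroxy-5-methylbenzaldehyde
Conditions: BBr3, CH2Cl2, −78 °C → rt; H2O
Reagents that add atoms: none
Why: BBr3 cleavage of an aryl methyl ether is standard, should spare the aryl bromide and the aldehyde, and frees the phenol needed for the later dearomatisation.

Step 3
Reactants: 4 (E)-pent-2-en-4-yn-1-ol
Product: 5 (E)-tert-butyldimethyl(pent-2-en-4-yn-1-yloxy)silane
Conditions: TBSCl, imidazole, CH2Cl2, 0 °C → rt
Reagents that add atoms: tert-butyldimethylsilyl chloride CC(C)(C)[Si](C)(C)Cl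
Why: Routine silylation of a primary alcohol that leaves the E-enyne untouched.

Step 4
Reactants: 3 2-bromo-4-hydroxy-5-methylbenzaldehyde; 5 (E)-tert-butyldimethyl(pent-2-en-4-yn-1-yloxy)silane
Product: 6 4-hydroxy-5-methyl-2-[(E)-5-(tert-butyldimethylsilyloxy)pent-3-en-1-yn-1-yl]benzaldehyde
Conditions: PdCl2(PPh3)2 (3 mol%), CuI (5 mol%), Et3N, THF, 50 °C
Reagents that add atoms: none
Why: Sonogashira coupling, in which the C–Br bond ortho to the formyl group adds readily to zerovalent palladium and unprotected hydroxybenzaldehydes of this kind are tolerated.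

Step 5
Reactants: 6 4-hydroxy-5-methyl-2-[(E)-5-(tert-butyldimethylsilyloxy)pent-3-en-1-yn-1-yl]benzaldehyde
Product: 7 (6R)-4-formyl-6-hydroxy-6-methyl-3-[(E)-5-(tert-butyldimethylsilyloxy)pent-3-en-1-yn-1-yl]cyclohexa-2,4-dien-1-one
Conditions: 2-(2-iodylphenyl)-4-isopropyl-4,5-dihydrooxazole (1.5 equiv, enantiomer chosen for the 6R configuration), THF, 0 °C → rt, dark; short silica plug, solution used at once
Reagents that add atoms: 2-(2-iodylphenyl)-4-isopropyl-4,5-dihydrooxazole (one enantiomer, drawn without its configuration) CC(C)C1COC(c2ccccc2I(=O)=O)=N1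
Why: Hydroxylative phenol dearomatisation by a chiral analogue of 2-iodoxybenzoic acid, known for 2-alkylphenols, in which the phenol binds to pentavalent iodine and an iodyl oxygen is passed within the complex to the methyl-bearing ortho carbon while the oxazoline stereocentre selects the face so that the carbinol carbon (C7 of the target) is set as R, the formyl group slowing the oxygen transfer but also the [4+2] dimerisation of the quinol.

Step 6
Reactants: 8 orsellinic acid (2,4-dihydroxy-6-methylbenzoic acid)
Product: 10 2,4-bis(triisopropylsilyloxy)-6-methylbenzoic acid, via triisopropylsilyl ester 9 (not isolated)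
Conditions: iPr3SiOTf (3.3 equiv), 2,6-lutidine, CH2Cl2, 0 °C → rt; then AcOH–THF–H2O, rt
Reagents that add atoms: triisopropylsilyl trifluoromethanesulfonate CC(C)[Si](OS(=O)(=O)C(F)(F)F)(C(C)C)C(C)C
Why: Exhaustive silylation followed by selective hydrolysis of the silyl ester, which is far more labile at silicon than the two aryl silyl ethers, should free only the carboxylic acid.

Step 7
Reactants: 7 (6R)-4-formyl-6-hydroxy-6-methyl-3-[(E)-5-(tert-butyldimethylsilyloxy)pent-3-en-1-yn-1-yl]cyclohexa-2,4-dien-1-one; 10 2,4-bis(triisopropylsilyloxy)-6-methylbenzoic acid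
Product: 11 (7R,8R)-7-hydroxy-7-methyl-6-oxo-3-[(E)-3-(tert-butyldimethylsilyloxy)prop-1-en-1-yl]-7,8-dihydro-6H-isochromen-8-yl 2,4-bis(triisopropylsilyloxy)-6-methylbenzoate
Conditions: (Ph3P)AuN(SO2CF3)2 (5 mol%), 10 (1.5 equiv), 4 Å molecular sieves, CH2Cl2, 0 °C → rt, slow addition of 7
Reagents that add atoms: none
Why: Proposed new method: The monovalent gold cation binds the alkyne, the formyl oxygen adds to C3 anti to gold, and because the carbocycle is no longer aromatic the resulting vinylgold species is a vinylogous oxocarbenium ion with positive charge at both C1 and C8 through C8a, so that acid 10 can add through oxygen at C8 and its proton can then cleave the C4–Au bond and return the catalyst. The closest known reaction types are the gold- or silver-catalysed cycloisomerisation of 2-alkynylbenzaldehydes with capture of a nucleophile at C1 to give 1H-isochromenes and the copper-catalysed cycloisomerisation of dearomatised alkynyl ortho-quinols to bicyclic pyrans. The pyran ring closes in the 6-endo-dig mode, which should be preferred to 5-exo-dig because C3 is the δ-carbon of the C6 dienone and the six-membered cation is conjugated. The new C8 stereocentre is controlled by the C7 stereocentre, since the incoming acid can hydrogen-bond to the C7 hydroxyl and approaches anti to the C7 methyl group, which places the ester cis to the hydroxyl (8R). The step needs C8 over C1 selectivity, which rests on the C1 acylal re-ionising easily whereas the C8 ester keeps the conjugation from O2 through C1=C8a and C4a=C5 to the C6 carbonyl and is the thermodynamic product, and slow addition of 7 keeps its concentration low so that cyclisation outruns [4+2] dimerisation.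

Step 8
Reactants: 11 (7R,8R)-7-hydroxy-7-methyl-6-oxo-3-[(E)-3-(tert-butyldimethylsilyloxy)prop-1-en-1-yl]-7,8-dihydro-6H-isochromen-8-yl 2,4-bis(triisopropylsilyloxy)-6-methylbenzoate
Product: 12 (7R,8R)-7-hydroxy-3-[(E)-3-hydroxyprop-1-en-1-yl]-7-methyl-6-oxo-7,8-dihydro-6H-isochromen-8-yl 2,4-bis(triisopropylsilyloxy)-6-methylbenzoate
Conditions: HF·pyridine, pyridine, THF, 0 °C → rt
Reagents that add atoms: none
Why: Buffered HF desilylation removes a primary alkyl TBS ether much faster than the bulkier aryl triisopropylsilyl ethers, and the non-nucleophilic medium should leave the C8 ester and both stereocentres alone.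

Step 9
Reactants: 12 (7R,8R)-7-hydroxy-3-[(E)-3-hydroxyprop-1-en-1-yl]-7-methyl-6-oxo-7,8-dihydro-6H-isochromen-8-yl 2,4-bis(triisopropylsilyloxy)-6-methylbenzoate
Product: 13 (7R,8R)-7-hydroxy-7-methyl-6-oxo-3-[(E)-3-oxoprop-1-en-1-yl]-7,8-dihydro-6H-isochromen-8-yl 2,4-bis(triisopropylsilyloxy)-6-methylbenzoate
Conditions: MnO2, CH2Cl2, rt
Reagents that add atoms: none
Why: MnO2 oxidises allylic (here dienylic) primary alcohols selectively to the enal and does not touch the tertiary C7 carbinol or the silyl ethers.

Step 10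
Reactants: 13 (7R,8R)-7-hydroxy-7-methyl-6-oxo-3-[(E)-3-oxoprop-1-en-1-yl]-7,8-dihydro-6H-isochromen-8-yl 2,4-bis(triisopropylsilyloxy)-6-methylbenzoate
Product: 14 (E)-3-[(7R,8R)-8-{[2,4-bis(triisopropylsilyloxy)-6-methylbenzoyl]oxy}-7-hydroxy-7-methyl-6-oxo-7,8-dihydro-6H-isochromen-3-yl]prop-2-enoic acid
Conditions: NaClO2, NaH2PO4, 2-methyl-2-butene, t-BuOH–H2O, 0 °C → rt
Reagents that add atoms: sodium chlorite [Na+].[O-]Cl=O
Why: Pinnick oxidation converts the enal into the acid without isomerising the E alkene, the large excess of 2-methyl-2-butene removing hypochlorous acid before it can chlorinate the electron-rich pyran–dienone system.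

Step 11
Reactants: 14 (E)-3-[(7R,8R)-8-{[2,4-bis(triisopropylsilyloxy)-6-methylbenzoyl]oxy}-7-hydroxy-7-methyl-6-oxo-7,8-dihydro-6H-isochromen-3-yl]prop-2-enoic acid
Product: 15 (E)-3-[(7R,8R)-8-[(2,4-dihydroxy-6-methylbenzoyl)oxy]-7-hydroxy-7-methyl-6-oxo-7,8-dihydro-6H-isochromen-3-yl]prop-2-enoic acid
Conditions: Bu4NF–AcOH (1:1, 3 equiv), THF, 0 °C; pH 4 buffer work-up
Reagents that add atoms: none
Why: Buffered fluoride cleaves aryl silyl ethers rapidly at 0 °C, and the acetic acid buffer should suppress base-induced acyl migration from O8 to O7 and opening of the pyran ring, so both stereocentres are kept.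

**Compound list**
1 | 5-bromo-2-methylanisole | COc1cc(Br)ccc1C | starting material
2 | 2-bromo-4-methoxy-5-methylbenzaldehyde | O=Cc1cc(C)c(OC)cc1Br | intermediate
3 | 2-bromo-4-hydroxy-5-methylbenzaldehyde | O=Cc1cc(C)c(O)cc1Br | intermediate
4 | (E)-pent-2-en-4-yn-1-ol | C#C/C=C/CO | starting material
5 | (E)-tert-butyldimethyl(pent-2-en-4-yn-1-yloxy)silane | C#C/C=C/CO[Si](C)(C)C(C)(C)C | intermediate
6 | 4-hydroxy-5-methyl-2-[(E)-5-(tert-butyldimethylsilyloxy)pent-3-en-1-yn-1-yl]benzaldehyde | O=Cc1cc(C)c(O)cc1C#C/C=C/CO[Si](C)(C)C(C)(C)C | intermediate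
7 | (6R)-4-formyl-6-hydroxy-6-methyl-3-[(E)-5-(tert-butyldimethylsilyloxy)pent-3-en-1-yn-1-yl]cyclohexa-2,4-dien-1-one | O=CC1=C[C@@](C)(O)C(=O)C=C1C#C/C=C/CO[Si](C)(C)C(C)(C)C | intermediate
8 | orsellinic acid (2,4-dihydroxy-6-methylbenzoic acid) | Cc1cc(O)cc(O)c1C(=O)O | starting material
9 | triisopropylsilyl 2,4-bis(triisopropylsilyloxy)-6-methylbenzoate (not isolated) | Cc1cc(O[Si](C(C)C)(C(C)C)C(C)C)cc(O[Si](C(C)C)(C(C)C)C(C)C)c1C(=O)O[Si](C(C)C)(C(C)C)C(C)C | intermediate
10 | 2,4-bis(triisopropylsilyloxy)-6-methylbenzoic acid | Cc1cc(O[Si](C(C)C)(C(C)C)C(C)C)cc(O[Si](C(C)C)(C(C)C)C(C)C)c1C(=O)O | intermediate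
11 | (7R,8R)-7-hydroxy-7-methyl-6-oxo-3-[(E)-3-(tert-butyldimethylsilyloxy)prop-1-en-1-yl]-7,8-dihydro-6H-isochromen-8-yl 2,4-bis(triisopropylsilyloxy)-6-methylbenzoate | Cc1cc(O[Si](C(C)C)(C(C)C)C(C)C)cc(O[Si](C(C)C)(C(C)C)C(C)C)c1C(=O)O[C@@H]1C2=COC(/C=C/CO[Si](C)(C)C(C)(C)C)=CC2=CC(=O)[C@]1(C)O | intermediate
12 | (7R,8R)-7-hydroxy-3-[(E)-3-hydroxyprop-1-en-1-yl]-7-methyl-6-oxo-7,8-dihydro-6H-isochromen-8-yl 2,4-bis(triisopropylsilyloxy)-6-methylbenzoate | Cc1cc(O[Si](C(C)C)(C(C)C)C(C)C)cc(O[Si](C(C)C)(C(C)C)C(C)C)c1C(=O)O[C@@H]1C2=COC(/C=C/CO)=CC2=CC(=O)[C@]1(C)O | intermediate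
13 | (7R,8R)-7-hydroxy-7-methyl-6-oxo-3-[(E)-3-oxoprop-1-en-1-yl]-7,8-dihydro-6H-isochromen-8-yl 2,4-bis(triisopropylsilyloxy)-6-methylbenzoate | Cc1cc(O[Si](C(C)C)(C(C)C)C(C)C)cc(O[Si](C(C)C)(C(C)C)C(C)C)c1C(=O)O[C@@H]1C2=COC(/C=C/C=O)=CC2=CC(=O)[C@]1(C)O | intermediate
14 | (E)-3-[(7R,8R)-8-{[2,4-bis(triisopropylsilyloxy)-6-methylbenzoyl]oxy}-7-hydroxy-7-methyl-6-oxo-7,8-dihydro-6H-isochromen-3-yl]prop-2-enoic acid | Cc1cc(O[Si](C(C)C)(C(C)C)C(C)C)cc(O[Si](C(C)C)(C(C)C)C(C)C)c1C(=O)O[C@@H]1C2=COC(/C=C/C(=O)O)=CC2=CC(=O)[C@]1(C)O | intermediate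
15 | (E)-3-[(7R,8R)-8-[(2,4-dihydroxy-6-methylbenzoyl)oxy]-7-hydroxy-7-methyl-6-oxo-7,8-dihydro-6H-isochromen-3-yl]prop-2-enoic acid | Cc1cc(O)cc(O)c1C(=O)O[C@@H]1C2=COC(/C=C/C(=O)O)=CC2=CC(=O)[C@]1(C)O | target

**Step count:** 11 steps in total; longest linear sequence 9 steps (1, 2, 4, 5, 7, 8, 9, 10, 11).

**Steps most likely to fail**

Step 7 (proposed new method). The quinol may dimerise by [4+2] cycloaddition before it cyclises. The cation may be intercepted by traces of water, or may stay at the C1 acylal stage and hydrolyse. The acid may add to both faces of C8. The fallback separates the two bond formations and avoids the cation, using two known reaction types. It sets out from 7 and 10. Amine-promoted oxa-Michael addition of the acid (Et3N, 0.2 equiv, THF, −20 °C) to C8, which is both the β-carbon of the enal and the δ-carbon of the dienone, should give the vinylogous acid adduct F1. Without isolation, CuI (10 mol%) then closes the pyran ring by cycloisomerisation of the enol oxygen onto the alkyne, as is established for alkynyl vinylogous acids. The fallback comes back to the route at 11.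

Step 5. Oxygen transfer to the electron-poor ring may be slow. Oxygen may also be delivered to the unsubstituted ortho carbon and lead on to an ortho-quinone. Facial discrimination may be incomplete, and the quinol may dimerise during a long reaction. The fallback changes the oxidation level so that the ring is no longer deactivated. It sets out from 6. NaBH4 in MeOH at 0 °C reduces the aldehyde to the benzylic alcohol F2. The same iodyl reagent, as the enantiomer that leads to the 6R series, hydroxylates this ordinary 2-alkylphenol to the quinol carbinol F3. MnO2 in CH2Cl2 then oxidises its dienylic primary alcohol, which returns the route to 7.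

Step 8. The aryl silyl groups, activated by the ortho and para ester, may be lost together with the alkyl one, or HF may promote ionisation of the C8 ester. The fallback gives up the protected late-stage oxidation. It sets out from 11. Bu4NF–AcOH in THF removes all three silyl groups to give the triol F4. MnO2 oxidises only its allylic alcohol to the phenolic enal F5. Pinnick oxidation with a large excess of 2-methyl-2-butene then gives the acid directly, so the fallback comes back at 15.

**Further compounds**
F1 | step 7 | (1R,6R)-2-formyl-5,6-dihydroxy-6-methyl-3-[(E)-5-(tert-butyldimethylsilyloxy)pent-3-en-1-yn-1-yl]cyclohexa-2,4-dien-1-yl 2,4-bis(triisopropylsilyloxy)-6-methylbenzoate | O=CC1=C(C#C/C=C/CO[Si](C)(C)C(C)(C)C)C=C(O)[C@](C)(O)[C@@H]1OC(=O)c1c(C)cc(O[Si](C(C)C)(C(C)C)C(C)C)cc1O[Si](C(C)C)(C(C)C)C(C)C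
F2 | step 5 | 4-(hydroxymethyl)-2-methyl-5-[(E)-5-(tert-butyldimethylsilyloxy)pent-3-en-1-yn-1-yl]phenol | OCc1cc(C)c(O)cc1C#C/C=C/CO[Si](C)(C)C(C)(C)C
F3 | step 5 | (6R)-6-hydroxy-4-(hydroxymethyl)-6-methyl-3-[(E)-5-(tert-butyldimethylsilyloxy)pent-3-en-1-yn-1-yl]cyclohexa-2,4-dien-1-one | OCC1=C[C@@](C)(O)C(=O)C=C1C#C/C=C/CO[Si](C)(C)C(C)(C)C
F4 | step 8 | (7R,8R)-7-hydroxy-3-[(E)-3-hydroxyprop-1-en-1-yl]-7-methyl-6-oxo-7,8-dihydro-6H-isochromen-8-yl 2,4-dihydroxy-6-methylbenzoate | Cc1cc(O)cc(O)c1C(=O)O[C@@H]1C2=COC(/C=C/CO)=CC2=CC(=O)[C@]1(C)O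
F5 | step 8 | (7R,8R)-7-hydroxy-7-methyl-6-oxo-3-[(E)-3-oxoprop-1-en-1-yl]-7,8-dihydro-6H-isochromen-8-yl 2,4-dihydroxy-6-methylbenzoate | Cc1cc(O)cc(O)c1C(=O)O[C@@H]1C2=COC(/C=C/C=O)=CC2=CC(=O)[C@]1(C)O
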